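**Retrosynthetic overview**
- 10 ⇒ 7: the benzylic C1–O bond is made last, by anodic oxidation of the benzylic C–H of 7. The C3 veratrate closes onto the benzylic cation and water reopens the ring, so the acyl group moves from O3 to O1 and C1 is set by C2/C3.
- 7 ⇒ 5 + 6: O-acylation of the C3 carbinol with 3,4-dimethoxybenzoyl chloride.
- 5 ⇒ 1 + 2: SN2 opening of C2-symmetric (2S,3S)-2,3-epoxybutane by the 3,4,5-trimethoxybenzyl Grignard reagent; the epoxide brings in C2 (inversion) and C3 (retention).
- Rings: the target is acyclic; the only ring ever formed is the transient 1,3-dioxan-2-ylium 8 in the last step.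

Assumption: (2S,3S)-2,3-dimethyloxirane (the epoxide of (2S,3S)-butane-2,3-diol) is bought as such; 1 and 6 are catalogue compounds.

**Step 1**
Reactants: 1 3,4,5-trimethoxybenzyl chloride; 2 (2S,3S)-2,3-dimethyloxirane
Product: 5 (2S,3S)-3-methyl-4-(3,4,5-trimethoxyphenyl)butan-2-ol, via benzylic Grignard reagent 3 (not isolated), via chloromagnesium alkoxide 4 (not isolated)
Conditions: Mg, THF, 0 °C (slow addition of 1); then CuI (10 mol%), 2 (1.2 equiv), −30 → 0 °C; 1 M HCl
Reagents that add atoms: none
Why: Cu-catalysed SN2 ring opening of an epoxide by a benzylic Grignard reagent; 2 is C2-symmetric, so there is no regiochemical choice, and attack with inversion at one carbon (the future C2) and retention at the carbinol carbon (C3) gives the 2,3-syn (2S,3S) alcohol as one diastereomer, both centres coming from 2.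

**Step 2**
Reactants: 5 (2S,3S)-3-methyl-4-(3,4,5-trimethoxyphenyl)butan-2-ol; 6 3,4-dimethoxybenzoyl chloride
Product: 7 (2S,3S)-3-methyl-4-(3,4,5-trimethoxyphenyl)butan-2-yl 3,4-dimethoxybenzoate
Conditions: 6 (1.3 equiv), Et3N (2 equiv), DMAP (10 mol%), CH2Cl2, 0 °C → rt
Reagents that add atoms: none
Why: DMAP-catalysed acylation of a secondary alcohol by an acid chloride (nucleophilic acyl substitution via the N-acylpyridinium); the carbinol C–O bond is not touched, so both stereocentres are retained, and the ester placed here is the group later relayed to C1.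

**Step 3**
Reactants: 7 (2S,3S)-3-methyl-4-(3,4,5-trimethoxyphenyl)butan-2-yl 3,4-dimethoxybenzoate
Product: 10 (1R,2R,3S)-3-hydroxy-2-methyl-1-(3,4,5-trimethoxyphenyl)butyl 3,4-dimethoxybenzoate (CNP0167175.1), via dioxanylium cation 8 (not isolated), via cyclic hemiorthoester 9 (not isolated)
Conditions: graphite(+)|Pt(−), undivided cell, 5 mA cm⁻², 2.3 F mol⁻¹, nBu4NBF4 (0.1 M), 2,4,6-collidine (2 equiv), HFIP/CH2Cl2 1:4, 0 °C; then H2O, AcOH–NaOAc buffer (pH ≈ 4), 0 °C → rt; non-basic work-up
Reagents that add atoms: water, O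
Why: Proposed new method: anodic benzylic C–H acyloxylation with acyl relay from a neighbouring ester – the trimethoxyaryl ring (Ep about 1.3–1.4 V vs SCE, estimated) is oxidised in preference to the ester-deactivated veratroyl ring (about 1.7 V, estimated), the radical cation loses the benzylic proton to collidine and the radical is oxidised again (ECE) to the benzylic cation, which is trapped 6-exo by the carbonyl oxygen of the C3 veratrate to give the aryl-stabilised 1,3-dioxan-2-ylium 8 (positively charged, hence shielded from over-oxidation; any benzylic HFIP ether re-ionises to the same ion); A(1,3) strain holds C2–H in the plane of the benzylic cation, so the tethered carbonyl reaches only the face on which C3 sits (chair transition state, aryl and C2-methyl equatorial), which sets C1 as R (1,2-anti, 1,3-anti) under control of the bought centres C2 and C3; water then gives hemiorthoester 9, whose kinetic, weakly acid-catalysed collapse is expected to break the bond to the less hindered, more basic O3 and leave the veratrate on the more hindered benzylic oxygen; closest known reaction types are the anodic side-chain acetoxylation/methoxylation of methoxytoluenes, electrochemical benzylic functionalisation in HFIP, anchimeric assistance by esters through acyloxonium ions, and the hydrolysis of cyclic ortho esters to the mono-ester of the more hindered hydroxyl.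

**Compound list**
1 | 3,4,5-trimethoxybenzyl chloride (5-(chloromethyl)-1,2,3-trimethoxybenzene) | COc1cc(CCl)cc(OC)c1OC | starting material
2 | (2S,3S)-2,3-dimethyloxirane (trans-(2S,3S)-2,3-epoxybutane) | C[C@@H]1O[C@H]1C | starting material
3 | (3,4,5-trimethoxybenzyl)magnesium chloride | COc1cc(C[Mg]Cl)cc(OC)c1OC | intermediate
4 | chloromagnesium (2S,3S)-3-methyl-4-(3,4,5-trimethoxyphenyl)butan-2-olate | COc1cc(C[C@H](C)[C@H](C)O[Mg]Cl)cc(OC)c1OC | intermediate
5 | (2S,3S)-3-methyl-4-(3,4,5-trimethoxyphenyl)butan-2-ol | COc1cc(C[C@H](C)[C@H](C)O)cc(OC)c1OC | intermediate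
6 | 3,4-dimethoxybenzoyl chloride | COc1ccc(C(Cl)=O)cc1OC | starting material
7 | (2S,3S)-3-methyl-4-(3,4,5-trimethoxyphenyl)butan-2-yl 3,4-dimethoxybenzoate | COc1cc(C[C@H](C)[C@H](C)OC(=O)c2ccc(OC)c(OC)c2)cc(OC)c1OC | intermediate
8 | 2-(3,4-dimethoxyphenyl)-5,6-dimethyl-4-(3,4,5-trimethoxyphenyl)-1,3-dioxan-2-ylium, 4-aryl/5-methyl trans, 5-methyl/6-methyl cis, chain carbons configured as in 10 (BF4⁻ from the electrolyte as counter-ion) | COc1ccc(C2=[O+][C@@H](C)[C@@H](C)[C@H](c3cc(OC)c(OC)c(OC)c3)O2)cc1OC | intermediate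
9 | 2-(3,4-dimethoxyphenyl)-5,6-dimethyl-4-(3,4,5-trimethoxyphenyl)-1,3-dioxan-2-ol, ring configuration as in 8, both C2 epimers | COc1ccc(C2(O)O[C@@H](C)[C@@H](C)[C@H](c3cc(OC)c(OC)c(OC)c3)O2)cc1OC | intermediate
10 | (1R,2R,3S)-3-hydroxy-2-methyl-1-(3,4,5-trimethoxyphenyl)butyl 3,4-dimethoxybenzoate | COc1ccc(C(=O)O[C@@H](c2cc(OC)c(OC)c(OC)c2)[C@H](C)[C@H](C)O)cc1OC | target

**Totals**
Total step count: 3. Longest linear sequence: 3 steps (1/2 → 5 → 7 → 10).

**Steps most likely to fail**

Step 3 (the proposed anodic acyl relay) carries the most risk. The arene radical cation may couple or be attacked on the ring instead of losing the benzylic proton. The facial selectivity at C1 may be lower than the A(1,3) model predicts. Hemiorthoester 9 may open partly to the regioisomer (C1–OH, ester on O3), or the ester may migrate afterwards under base. The fallback uses only known chemistry, sets out from 5 and comes back at 10. Alcohol 5 is silylated (TBSCl, imidazole, DMF) to tert-butyl(dimethyl){[(2S,3S)-3-methyl-4-(3,4,5-trimethoxyphenyl)butan-2-yl]oxy}silane F1. Benzylic oxidation of the electron-rich arylalkane with DDQ in wet CH2Cl2 gives (2R,3S)-3-[(tert-butyldimethylsilyl)oxy]-2-methyl-1-(3,4,5-trimethoxyphenyl)butan-1-one F2. Felkin–Anh reduction with L-Selectride (THF, −78 °C) gives the 1,2-anti alcohol (1R,2S,3S)-3-[(tert-butyldimethylsilyl)oxy]-2-methyl-1-(3,4,5-trimethoxyphenyl)butan-1-ol F3. Acylation with 6 (Et3N, DMAP) gives (1R,2S,3S)-3-[(tert-butyldimethylsilyl)oxy]-2-methyl-1-(3,4,5-trimethoxyphenyl)butyl 3,4-dimethoxybenzoate F4, and HF·pyridine (THF, 0 °C, no base) removes the silyl group to give 10. Here the protecting group fixes the regiochemistry and C2 controls C1 in the reduction.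

Step 1 is next. The electron-rich benzylic chloride tends to Wurtz homocoupling during Grignard formation, the 2,3-disubstituted epoxide opens slowly and can give the chlorohydrin, and 2 is volatile. The fallback sets out from 1 and comes back at 5. The dianion of ethyl (S)-3-hydroxybutanoate F5 (bought; LDA 2.2 equiv, THF/DMPU, −50 → −20 °C) is alkylated with 1 (Fráter–Seebach, anti) to give ethyl (2S,3S)-3-hydroxy-2-[(3,4,5-trimethoxyphenyl)methyl]butanoate F6. LiAlH4 reduces it to (2R,3S)-2-[(3,4,5-trimethoxyphenyl)methyl]butane-1,3-diol F7. Selective primary tosylation (TsCl, pyridine, 0 °C) gives (2R,3S)-3-hydroxy-2-[(3,4,5-trimethoxyphenyl)methyl]butyl 4-methylbenzenesulfonate F8, and LiEt3BH (THF, 0 °C) reduces the tosylate to the methyl group of 5. C3 is then bought in the hydroxy ester and C2 is set by it in the chelated dianion.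

Step 2 is the most reliable, but acylation of the hindered secondary alcohol under amine/DMAP conditions could stall. The fallback sets out from alkoxide 4 and comes back at 7. Before the acidic quench of step 1, the chloromagnesium alkoxide is acylated directly in the flask with 6 (1.3 equiv, cat. DMAP, THF, 0 °C → rt). This replaces acylation of the neutral alcohol by acylation of the metal alkoxide and removes the isolation of 5; it makes no new compound.

**Further compounds**
F1 | step 3 | tert-butyl(dimethyl){[(2S,3S)-3-methyl-4-(3,4,5-trimethoxyphenyl)butan-2-yl]oxy}silane | COc1cc(C[C@H](C)[C@H](C)O[Si](C)(C)C(C)(C)C)cc(OC)c1OC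
F2 | step 3 | (2R,3S)-3-[(tert-butyldimethylsilyl)oxy]-2-methyl-1-(3,4,5-trimethoxyphenyl)butan-1-one | COc1cc(C(=O)[C@H](C)[C@H](C)O[Si](C)(C)C(C)(C)C)cc(OC)c1OC
F3 | step 3 | (1R,2S,3S)-3-[(tert-butyldimethylsilyl)oxy]-2-methyl-1-(3,4,5-trimethoxyphenyl)butan-1-ol | COc1cc([C@H](O)[C@H](C)[C@H](C)O[Si](C)(C)C(C)(C)C)cc(OC)c1OC
F4 | step 3 | (1R,2S,3S)-3-[(tert-butyldimethylsilyl)oxy]-2-methyl-1-(3,4,5-trimethoxyphenyl)butyl 3,4-dimethoxybenzoate | COc1ccc(C(=O)O[C@@H](c2cc(OC)c(OC)c(OC)c2)[C@H](C)[C@H](C)O[Si](C)(C)C(C)(C)C)cc1OC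
F5 | step 1 | ethyl (S)-3-hydroxybutanoate (bought) | C[C@H](O)CC(=O)OCC
F6 | step 1 | ethyl (2S,3S)-3-hydroxy-2-[(3,4,5-trimethoxyphenyl)methyl]butanoate | COc1cc(C[C@H](C(=O)OCC)[C@H](C)O)cc(OC)c1OC
F7 | step 1 | (2R,3S)-2-[(3,4,5-trimethoxyphenyl)methyl]butane-1,3-diol | COc1cc(C[C@H](CO)[C@H](C)O)cc(OC)c1OC
F8 | step 1 | (2R,3S)-3-hydroxy-2-[(3,4,5-trimethoxyphenyl)methyl]butyl 4-methylbenzenesulfonate | COc1cc(C[C@H](COS(=O)(=O)c2ccc(C)cc2)[C@H](C)O)cc(OC)c1OC
F0 | step 2 | none | none
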